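## Retrosynthetic overview

1. The ten-membered ring is closed last, at C1–C10, by an intramolecular Ni/Cr alkenyl iodide–aldehyde coupling of seco-aldehyde 21; this also creates the free C1 carbinol, so no protecting group is needed there.
2. 21 comes from epoxy alcohol 17 by angeloylation and acetal hydrolysis.
3. Key bond C6–C7: the acyl radical of cis-epoxy aldehyde 15 adds to C7 of bromomethylbutenolide 8 (anti to C8) and Br• is expelled, giving the α-methylene lactone directly; a chelation-controlled ketone reduction then sets C6.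
4. Fragment A (8): acrolein + propynyl Grignard, kinetic resolution (C8), hydroalumination/iodination (Z-C9=C10), bromomethylacrylate ester, ring-closing metathesis. Fragment B (15): but-2-yn-1-ol to the Z-iodide, Negishi coupling, Sharpless epoxidation (C4, C5), oxidation.
5. Ring order: butenolide and oxirane in parallel, then fragment union, then the carbocycle.

Assumption: germacrane numbering is used throughout (C8 lactone carbinol, C7 ring-fusion CH, C6 angeloyloxy carbon, C4/C5 epoxide, C1 carbinol, C9=C10 ring alkene, C11–C13 methylene lactone); the SMILES strings are authoritative, and the CIP label of one and the same centre can change between intermediates.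

## Route

Step 1
Reactants: 1 acrolein (prop-2-enal); 2 prop-1-yn-1-ylmagnesium bromide
Product: 3 rac-hex-1-en-4-yn-3-ol
Conditions: THF, −78 to 0 °C; then H2O
Reagents that add atoms: none
Why: Grignard 1,2-addition of the alkynyl nucleophile to the enal carbonyl gives the racemic vinyl propynyl carbinol.

Step 2
Reactants: 3 rac-hex-1-en-4-yn-3-ol
Product: 4 (3R)-hex-1-en-4-yn-3-ol
Conditions: Ti(OiPr)4 (0.15 equiv), D-(−)-diisopropyl tartrate (0.2 equiv), tBuOOH (0.6 equiv), 4 Å MS, CH2Cl2, −20 °C, about 55% conversion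
Reagents that add atoms: none
Why: Sharpless kinetic resolution: with the D-(−)-tartrate the 3S enantiomer is epoxidised at its vinyl group much faster (erythro epoxy alcohol), so (3R)-4 is recovered in high ee, which sets C8.

Step 3
Reactants: 4 (3R)-hex-1-en-4-yn-3-ol
Product: 5 (3R,4Z)-5-iodohexa-1,4-dien-3-ol
Conditions: NaAlH2(OCH2CH2OMe)2 (1.5 equiv), THF, 0 °C; then I2, −78 °C
Reagents that add atoms: iodine, II
Why: Alkoxide-directed trans-hydroalumination of the propargylic alcohol places aluminium on the distal alkyne carbon and iodinolysis with retention gives the Z-alkenyl iodide (C9=C10 geometry); the vinyl group and the carbinol centre are untouched.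

Step 4
Reactants: 5 (3R,4Z)-5-iodohexa-1,4-dien-3-ol; 6 2-(bromomethyl)prop-2-enoic acid
Product: 7 (3R,4Z)-5-iodohexa-1,4-dien-3-yl 2-(bromomethyl)prop-2-enoate
Conditions: DCC, DMAP (5 mol %), CH2Cl2, −20 to 0 °C
Reagents that add atoms: none
Why: Steglich esterification; low temperature and only catalytic DMAP keep the allylic bromide intact.

Step 5
Reactants: 7 (3R,4Z)-5-iodohexa-1,4-dien-3-yl 2-(bromomethyl)prop-2-enoate
Product: 8 (5R)-3-(bromomethyl)-5-[(Z)-2-iodoprop-1-enyl]furan-2(5H)-one
Conditions: second-generation Hoveyda–Grubbs catalyst (5 mol %), toluene, 80 °C, 5 mM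
Reagents that add atoms: none
Why: Ring-closing metathesis between the terminal vinyl group and the 1,1-disubstituted acrylate (loss of ethene) closes the butenolide; the trisubstituted iodoalkene does not take part.

Step 6
Reactants: 9 but-2-yn-1-ol
Product: 10 (2Z)-3-iodobut-2-en-1-ol
Conditions: NaAlH2(OCH2CH2OMe)2, THF, 0 °C; then I2, −78 °C
Reagents that add atoms: iodine, II
Why: The same hydroxyl-directed trans-hydroalumination/iodination gives the known Z-iodide, which fixes the cis relationship of C3 and C6 on the future epoxide.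

Step 7
Reactants: 10 (2Z)-3-iodobut-2-en-1-ol; 11 3-bromo-1,1-dimethoxypropane
Product: 13 (2Z)-6,6-dimethoxy-3-methylhex-2-en-1-ol, via (3,3-dimethoxypropyl)zinc bromide 12 (not isolated)
Conditions: 11, Zn dust, LiCl, THF, 50 °C; then 10, Pd(OAc)2 (2 mol %), SPhos (4 mol %), THF, 25 °C
Reagents that add atoms: none
Why: Knochel zinc insertion followed by Negishi coupling, which retains the alkene geometry; alkylzinc halides tolerate the free hydroxyl under these conditions.

Step 8
Reactants: 13 (2Z)-6,6-dimethoxy-3-methylhex-2-en-1-ol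
Product: 14 [(2S,3R)-3-(3,3-dimethoxypropyl)-3-methyloxiran-2-yl]methanol
Conditions: Ti(OiPr)4 (10 mol %), L-(+)-diethyl tartrate (12 mol %), tBuOOH, 4 Å MS, CH2Cl2, −20 °C
Reagents that add atoms: tert-butyl hydroperoxide, CC(C)(C)OO
Why: Sharpless asymmetric epoxidation; the L-(+)-tartrate gives the (2S,3R) cis-epoxide from this Z-3-methyl allylic alcohol (as with nerol), which sets C4 and C5.

Step 9
Reactants: 14 [(2S,3R)-3-(3,3-dimethoxypropyl)-3-methyloxiran-2-yl]methanol
Product: 15 (2R,3R)-3-(3,3-dimethoxypropyl)-3-methyloxirane-2-carbaldehyde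
Conditions: Dess–Martin periodinane, pyridine, CH2Cl2, 0 °C
Reagents that add atoms: none
Why: Buffered Dess–Martin oxidation gives the cis-epoxy aldehyde without touching the acetal or the epoxide (the descriptor at the aldehyde-bearing carbon changes by priority only).

Step 10
Reactants: 8 (5R)-3-(bromomethyl)-5-[(Z)-2-iodoprop-1-enyl]furan-2(5H)-one; 15 (2R,3R)-3-(3,3-dimethoxypropyl)-3-methyloxirane-2-carbaldehyde
Product: 17 (4S,5R)-4-[(S)-[(2S,3R)-3-(3,3-dimethoxypropyl)-3-methyloxiran-2-yl](hydroxy)methyl]-5-[(Z)-2-iodoprop-1-enyl]-3-methylideneoxolan-2-one, via epoxy ketone 16 (not isolated)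
Conditions: 15 (1.5 equiv), (nBu4N)4W10O32 (2 mol %), K2HPO4, MeCN, 390 nm LEDs, 10 °C; filter, concentrate cold; then Zn(BH4)2, Et2O, −30 °C
Reagents that add atoms: none
Why: Proposed new method: excited decatungstate abstracts the formyl hydrogen of 15 (the weakest and most hydridic C–H; the acyclic acetal C–H and the electron-poor C–H bonds of 8 should react more slowly), the σ-acyl radical (CO loss would give an unstabilised oxiranyl radical and is slow) adds to the β-carbon C7 of the butenolide anti to the C8 substituent, as in known photochemical acyl and acetal radical additions to 5-substituted furan-2(5H)-ones, and the α-carbonyl radical expels Br• by β-scission, as in radical allylations with 2-(bromomethyl)acrylates, leaving the exo-methylene; Br• is reduced by the reduced polyoxometalate and HBr is buffered; the closest known reactions are decatungstate Giese-type hydroacylation of electron-poor alkenes and radical addition–fragmentation allylation; the crude β-keto lactone 16 is reduced at once by Zn(BH4)2 under epoxide-chelation control (Oishi–Nakata) to the anti epoxy alcohol, which sets C6, while C7 is set trans to C8 by the radical addition.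

Step 11
Reactants: 17 the epoxy alcohol from step 10; 18 angelic acid [(Z)-2-methylbut-2-enoic acid]
Product: 20 (S)-[(2S,3R)-3-(3,3-dimethoxypropyl)-3-methyloxiran-2-yl][(2R,3R)-2-[(Z)-2-iodoprop-1-enyl]-4-methylidene-5-oxooxolan-3-yl]methyl (Z)-2-methylbut-2-enoate, via angelic 2,4,6-trichlorobenzoic anhydride 19 (not isolated)
Conditions: 18, 2,4,6-Cl3C6H2COCl, Et3N, toluene, 25 °C; then 17, toluene, 75 °C, no DMAP
Reagents that add atoms: none
Why: Yamaguchi-type acylation through the mixed anhydride without nucleophilic catalyst is the established way to form angelates without Z-to-E isomerisation; the C6 hydroxyl is the only one present.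

Step 12
Reactants: 20 the angelate dimethyl acetal from step 11
Product: 21 (S)-[(2S,3R)-3-methyl-3-(3-oxopropyl)oxiran-2-yl][(2R,3R)-2-[(Z)-2-iodoprop-1-enyl]-4-methylidene-5-oxooxolan-3-yl]methyl (Z)-2-methylbut-2-enoate
Conditions: PPTS (0.2 equiv), acetone/H2O (10:1), 40 °C
Reagents that add atoms: water, O
Why: Mild acid-catalysed acetal hydrolysis frees the C1 aldehyde; the epoxide (deactivated by the neighbouring acyloxy group), the esters and the alkenyl iodide tolerate PPTS.

Step 13
Reactants: 21 the seco-aldehyde alkenyl iodide from step 12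
Product: 22 (1R,4R,5S,6S,7R,8S,9Z)-6-angeloyloxy-4,5-epoxy-1-hydroxygermacra-9,11(13)-dien-12,8-olide (CNP0191628.1)
Conditions: CrCl2 (4 equiv), NiCl2 (2 mol %), Kishi oxazoline–sulfonamide ligand (4.4 equiv, antipode selected for 1R), Et3N (4.4 equiv), THF, 2 mM, 25 °C
Reagents that add atoms: none
Why: Intramolecular Nozaki–Hiyama–Kishi reaction: the Z-alkenylchromium species (geometry retained) adds only to the aldehyde, and the cis-alkene and cis-epoxide pre-organise the chain for ten-membered ring closure; C1 is set by the chiral sulfonamide ligand on chromium (reagent control), and which ligand antipode gives 1R has to be found by trial.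

## Compound list

1 | acrolein (prop-2-enal) | C=CC=O | starting material
2 | prop-1-yn-1-ylmagnesium bromide | CC#C[Mg]Br | starting material
3 | rac-hex-1-en-4-yn-3-ol | C=CC(O)C#CC | intermediate
4 | (3R)-hex-1-en-4-yn-3-ol | O[C@@H](C#CC)C=C | intermediate
5 | (3R,4Z)-5-iodohexa-1,4-dien-3-ol | O[C@@H](/C=C(/C)I)C=C | intermediate
6 | 2-(bromomethyl)prop-2-enoic acid | C=C(CBr)C(=O)O | starting material
7 | (3R,4Z)-5-iodohexa-1,4-dien-3-yl 2-(bromomethyl)prop-2-enoate | C=C(CBr)C(=O)O[C@@H](/C=C(/C)I)C=C | intermediate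
8 | (5R)-3-(bromomethyl)-5-[(Z)-2-iodoprop-1-enyl]furan-2(5H)-one | O=C1O[C@@H](/C=C(/C)I)C=C1CBr | intermediate
9 | but-2-yn-1-ol | CC#CCO | starting material
10 | (2Z)-3-iodobut-2-en-1-ol | OC/C=C(/C)I | intermediate
11 | 3-bromo-1,1-dimethoxypropane | COC(OC)CCBr | starting material
12 | (3,3-dimethoxypropyl)zinc bromide | COC(OC)CC[Zn]Br | intermediate
13 | (2Z)-6,6-dimethoxy-3-methylhex-2-en-1-ol | OC/C=C(/C)CCC(OC)OC | intermediate
14 | [(2S,3R)-3-(3,3-dimethoxypropyl)-3-methyloxiran-2-yl]methanol | OC[C@@H]1O[C@]1(C)CCC(OC)OC | intermediate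
15 | (2R,3R)-3-(3,3-dimethoxypropyl)-3-methyloxirane-2-carbaldehyde | O=C[C@@H]1O[C@]1(C)CCC(OC)OC | intermediate
16 | (4R,5R)-4-{[(2R,3R)-3-(3,3-dimethoxypropyl)-3-methyloxiran-2-yl]carbonyl}-5-[(Z)-2-iodoprop-1-enyl]-3-methylideneoxolan-2-one | C=C1C(=O)O[C@@H](/C=C(/C)I)[C@@H]1C(=O)[C@@H]2O[C@]2(C)CCC(OC)OC | intermediate
17 | (4S,5R)-4-[(S)-[(2S,3R)-3-(3,3-dimethoxypropyl)-3-methyloxiran-2-yl](hydroxy)methyl]-5-[(Z)-2-iodoprop-1-enyl]-3-methylideneoxolan-2-one | C=C1C(=O)O[C@@H](/C=C(/C)I)[C@@H]1[C@H](O)[C@@H]2O[C@]2(C)CCC(OC)OC | intermediate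
18 | angelic acid [(Z)-2-methylbut-2-enoic acid] | C/C=C(/C)C(=O)O | starting material
19 | angelic 2,4,6-trichlorobenzoic anhydride | C/C=C(/C)C(=O)OC(=O)c1c(Cl)cc(Cl)cc1Cl | intermediate
20 | (S)-[(2S,3R)-3-(3,3-dimethoxypropyl)-3-methyloxiran-2-yl][(2R,3R)-2-[(Z)-2-iodoprop-1-enyl]-4-methylidene-5-oxooxolan-3-yl]methyl (Z)-2-methylbut-2-enoate | C=C1C(=O)O[C@@H](/C=C(/C)I)[C@@H]1[C@H](OC(=O)/C(C)=C\C)[C@@H]2O[C@]2(C)CCC(OC)OC | intermediate
21 | (S)-[(2S,3R)-3-methyl-3-(3-oxopropyl)oxiran-2-yl][(2R,3R)-2-[(Z)-2-iodoprop-1-enyl]-4-methylidene-5-oxooxolan-3-yl]methyl (Z)-2-methylbut-2-enoate | C=C1C(=O)O[C@@H](/C=C(/C)I)[C@@H]1[C@H](OC(=O)/C(C)=C\C)[C@@H]2O[C@]2(C)CCC=O | intermediate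
22 | (1R,4R,5S,6S,7R,8S,9Z)-6-angeloyloxy-4,5-epoxy-1-hydroxygermacra-9,11(13)-dien-12,8-olide | C=C1C(=O)O[C@H]2/C=C(/C)[C@H](O)CC[C@@]3(C)O[C@H]3[C@@H](OC(=O)/C(C)=C\C)[C@H]12 | target

## Step count and risks

Total step count: 13. Longest linear sequence: 9 steps (steps 1–5, then 10–13); the second branch (steps 6–9, then 10–13) is 8 steps. The minor enantiomers left after steps 2 and 8 become diastereomers at step 10 and are removed there.

The three steps most likely to fail:

Step 10 (radical fragment union). Risks are competing hydrogen abstraction from the weak C8–H of 8 or from the acetal, ring opening or decarbonylation of the epoxy-acyl radical, and isomerisation of 16 to the endocyclic butenolide before reduction. Fallback: the same fragments are joined by a polar Barbier allylation. Setting out from 8 and 15, indium powder in THF/H2O converts 8 into [(5R)-5-[(Z)-2-iodoprop-1-enyl]-2-oxo-2,5-dihydrofuran-3-yl]methylindium dibromide F1. F1 adds through its γ-carbon (C7, anti to the C8 substituent, six-membered transition state) to the epoxy aldehyde under Felkin–Anh polar control (the same anti C5/C6 relationship) and gives 17 directly, where the fallback rejoins the route.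

Step 13 (ring closure and C1 configuration). Risks are oligomerisation and poor or wrong-sense ligand control at C1. Fallback: setting out from 21, the ring is closed without chiral ligand (CrCl2, NiCl2 cat., DMSO/THF, high dilution) to a mixture of 22 and its C1 epimer, the (1S)-alcohol F2. Dess–Martin oxidation converts both into the macrocyclic Z-enone, 1-oxo-22 F3. Reduction with (S)-Me-CBS oxazaborolidine and catecholborane at −78 °C (alkenyl as the large group, the sense that gives (R)-1-phenylethanol from acetophenone) delivers the 1R alcohol and comes back at 22.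

Step 5 (metathesis of the electron-poor, allylic-bromide-bearing acrylate). Risk is a sluggish ring closure or catalyst decomposition. Fallback: the bromomethyl group is installed after ring formation. Setting out from 5, acylation with acryloyl chloride/Et3N gives (3R,4Z)-5-iodohexa-1,4-dien-3-yl prop-2-enoate F4. Its ring-closing metathesis with second-generation Grubbs catalyst is routine and gives (5R)-5-[(Z)-2-iodoprop-1-enyl]furan-2(5H)-one F5. Morita–Baylis–Hillman hydroxymethylation (aqueous CH2O, imidazole) gives (5R)-3-(hydroxymethyl)-5-[(Z)-2-iodoprop-1-enyl]furan-2(5H)-one F6, and PBr3 converts it into the bromide, coming back at 8.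

Further compounds
F1 | step 10 | [(5R)-5-[(Z)-2-iodoprop-1-enyl]-2-oxo-2,5-dihydrofuran-3-yl]methylindium dibromide | O=C1O[C@@H](/C=C(/C)I)C=C1C[In](Br)Br
F2 | step 13 | (1S,4R,5S,6S,7R,8S,9Z)-6-angeloyloxy-4,5-epoxy-1-hydroxygermacra-9,11(13)-dien-12,8-olide (C1 epimer of 22) | C=C1C(=O)O[C@H]2/C=C(/C)[C@@H](O)CC[C@@]3(C)O[C@H]3[C@@H](OC(=O)/C(C)=C\C)[C@H]12
F3 | step 13 | (4R,5S,6S,7R,8S,9Z)-6-angeloyloxy-4,5-epoxy-1-oxogermacra-9,11(13)-dien-12,8-olide | C=C1C(=O)O[C@H]2/C=C(/C)C(=O)CC[C@@]3(C)O[C@H]3[C@@H](OC(=O)/C(C)=C\C)[C@H]12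
F4 | step 5 | (3R,4Z)-5-iodohexa-1,4-dien-3-yl prop-2-enoate | C=CC(=O)O[C@@H](/C=C(/C)I)C=C
F5 | step 5 | (5R)-5-[(Z)-2-iodoprop-1-enyl]furan-2(5H)-one | O=C1O[C@@H](/C=C(/C)I)C=C1
F6 | step 5 | (5R)-3-(hydroxymethyl)-5-[(Z)-2-iodoprop-1-enyl]furan-2(5H)-one | O=C1O[C@@H](/C=C(/C)I)C=C1CO
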